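**Plan**

- Numbering: drimane numbers C1–C12 for the terpenoid part (C3 lactone carbonyl, C4 the CMe2–O carbon, C11 the CH2 on C9, C12 the CH2 on C8). C1′–C6′ for the six-membered ring that comes from the phthalide (C1′ carries the lactone carbonyl, C2′ the carbinol, C4′ the ketone, C3′ and C5′ the methyls, C6′ the CH2O).
- Retrosynthesis: C2′–OH back to the ketone; then cut C8–C6′ (radical conjugate addition), C12–C3′ (palladium O-to-C allyl shift), C11–C5′ (dearomatising phenoxide alkylation) and the aryl ether O–C12. This leaves bromo allylic alcohol 13 and phthalide 16.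
- Forward: ring B from (R)-carvone, ring A (lactone) by acrylate ring-closing metathesis, then a seven-membered bridge C3′–C12–C8–C9–C11–C5′ over the dearomatised ring. Last, the cyclopentane C8–C9–C11–C5′–C6′, whose closing bond also completes the bicyclo[2.2.2]octane.
- Enabling feature: C6′ is the β-carbon of an alkylidene flanked by the C2′ ketone and the lactone carbonyl, and C8 is a tertiary carbon next to C7H2. A C7=C8 alkene therefore gives the C8 radical by hydrogen-atom transfer, and this radical closes 5-exo onto C6′.
- Stereochemistry: C5 from (R)-carvone, C10 by alkylation trans to the C5 substituent, C9 by a suprafacial [2,3] shift from the 7α-oxygen, C5′ by the tethered alkylation. C3′, C8 and C6′ are forced by the bridges, C1′ is set by equilibration, and C2′ by hydride attack anti to the lactone carbonyl.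

Key step: step 18

Remark: 5,7-dihydroxy-4-methylphthalide (14) is taken as purchasable; α is the face of H-5, β the face of the C10 methyl.

**Step 1**
Reactants: 1 (R)-(−)-carvone
Product: 2 (5R)-5-(2-hydroxypropan-2-yl)-2-methylcyclohex-2-en-1-one
Conditions: Co(acac)2 (cat.), PhSiH3, O2 (1 atm), THF, rt
Reagents that add atoms: dioxygen, O=O
Why: Mukaiyama hydration should place the hydroxyl on the electron-rich 1,1-disubstituted alkene (tertiary radical trapped by O2), the conjugated enone being a poor hydrogen-atom acceptor; no new stereocentre.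

**Step 2**
Reactants: 2 (5R)-5-(2-hydroxypropan-2-yl)-2-methylcyclohex-2-en-1-one
Product: 3 (5R)-5-(2-hydroxypropan-2-yl)-2,6-dimethylcyclohex-2-en-1-one (both C6 epimers)
Conditions: LiN(iPr)2 (2.2 equiv), THF, −78 °C; MeI, −78 → 0 °C
Reagents that add atoms: iodomethane, CI
Why: Kinetic α′-deprotonation of the enone (the alkoxide takes the second equivalent of base) and enolate methylation; the C6 epimer mixture is irrelevant because C6 is enolised again in step 3.

**Step 3**
Reactants: 3 (5R)-5-(2-hydroxypropan-2-yl)-2,6-dimethylcyclohex-2-en-1-one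
Product: 4 (5R,6S)-5-(2-hydroxypropan-2-yl)-2,6-dimethyl-6-(prop-2-en-1-yl)cyclohex-2-en-1-one
Conditions: LiN(iPr)2 (2.2 equiv), THF, −78 °C; allyl bromide, −78 → 0 °C
Reagents that add atoms: allyl bromide, C=CCBr
Why: Enolate alkylation anti to the neighbouring C5 substituent should give the quaternary C10 with allyl trans and methyl cis to the hydroxypropyl group, the C5/C10 relationship of the target.

**Step 4**
Reactants: 4 (5R,6S)-5-(2-hydroxypropan-2-yl)-2,6-dimethyl-6-(prop-2-en-1-yl)cyclohex-2-en-1-one
Product: 5 (1R,3S,4R,6R)-4-(2-hydroxypropan-2-yl)-1,3-dimethyl-3-(prop-2-en-1-yl)-7-oxabicyclo[4.1.0]heptan-2-one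
Conditions: 30% aq. H2O2, NaOH (cat.), MeOH, 0 °C
Reagents that add atoms: hydrogen peroxide, OO
Why: Weitz–Scheffer epoxidation, with hydroperoxide adding to C7 anti to the C5 substituent and the axial C10 methyl, should give the α-epoxide; oxa-Michael addition of the tertiary hydroxyl is reversible and should not divert material.

**Step 5**
Reactants: 5 (1R,3S,4R,6R)-4-(2-hydroxypropan-2-yl)-1,3-dimethyl-3-(prop-2-en-1-yl)-7-oxabicyclo[4.1.0]heptan-2-one
Product: 6 (1R,4R,5R)-5-(2-hydroxypropan-2-yl)-2,4-dimethyl-4-(prop-2-en-1-yl)cyclohex-2-en-1-ol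
Conditions: N2H4·H2O, AcOH (cat.), MeOH, 0 °C → rt
Reagents that add atoms: none
Why: Wharton transposition (epoxy hydrazone, loss of N2) should move the oxygen to C7 with retention of the C–O configuration (7α-OH) and place the alkene at C8=C9.

**Step 6**
Reactants: 6 (1R,4R,5R)-5-(2-hydroxypropan-2-yl)-2,4-dimethyl-4-(prop-2-en-1-yl)cyclohex-2-en-1-ol
Product: 7 tributylstannylmethyl ether of the secondary (C7) hydroxyl of 6
Conditions: KH, Bu3SnCH2I, THF, 0 °C
Reagents that add atoms: tributyl(iodomethyl)stannane, CCCC[Sn](CCCC)(CCCC)CI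
Why: Williamson etherification should take the accessible secondary allylic alkoxide in preference to the hindered tertiary one.

**Step 7**
Reactants: 7 tributylstannylmethyl ether of 6
Product: 8 [(1R,5R,6R)-5-(2-hydroxypropan-2-yl)-2,6-dimethyl-6-(prop-2-en-1-yl)cyclohex-2-en-1-yl]methanol
Conditions: n-BuLi (2.2 equiv), THF, −78 °C
Reagents that add atoms: none
Why: Wittig–Still [2,3]-sigmatropic rearrangement: tin–lithium exchange gives the α-alkoxymethyl-lithium, which should deliver CH2O suprafacially from the 7α-oxygen to the α-face of C9 (also anti to the C10 methyl), setting 9β-H and moving the alkene to C7=C8.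

**Step 8**
Reactants: 8 [(1R,5R,6R)-5-(2-hydroxypropan-2-yl)-2,6-dimethyl-6-(prop-2-en-1-yl)cyclohex-2-en-1-yl]methanol
Product: 9 2-[(1R,2S,3R)-3-(bromomethyl)-2,4-dimethyl-2-(prop-2-en-1-yl)cyclohex-4-en-1-yl]propan-2-ol
Conditions: CBr4, PPh3, CH2Cl2, 0 °C
Reagents that add atoms: carbon tetrabromide, BrC(Br)(Br)Br
Why: Appel bromination should be selective for the primary alcohol over the tertiary one.

**Step 9**
Reactants: 9 2-[(1R,2S,3R)-3-(bromomethyl)-2,4-dimethyl-2-(prop-2-en-1-yl)cyclohex-4-en-1-yl]propan-2-ol
Product: 10 2-[(1R,2S,3R)-3-(bromomethyl)-2,4-dimethyl-2-[(1E)-prop-1-en-1-yl]cyclohex-4-en-1-yl]propan-2-ol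
Conditions: RuHCl(CO)(PPh3)3 (cat.), toluene, 80 °C
Reagents that add atoms: none
Why: Ruthenium-hydride alkene isomerisation should move the terminal allyl double bond one position inward, leaving the trisubstituted ring alkene alone, so that the later metathesis closes a seven-membered ring.

**Step 10**
Reactants: 10 2-[(1R,2S,3R)-3-(bromomethyl)-2,4-dimethyl-2-[(1E)-prop-1-en-1-yl]cyclohex-4-en-1-yl]propan-2-ol
Product: 11 prop-2-enoate (acrylate) of the tertiary alcohol 10
Conditions: LiN(SiMe3)2, THF, −78 °C; acryloyl chloride, −78 → 0 °C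
Reagents that add atoms: acryloyl chloride, C=CC(=O)Cl
Why: O-acylation of the lithium tertiary alkoxide; the alkoxide cannot displace the bromide because C4 and C11 sit on opposite faces of ring B.

**Step 11**
Reactants: 11 acrylate of 10
Product: 12 11-bromo-4-oxa-A-homodrima-1,7-dien-3-one (5α-H, 9β-H, 10β-CH3; ring A seven-membered unsaturated lactone; CH2Br α on C9)
Conditions: second-generation Hoveyda–Grubbs catalyst (cat.), toluene, 80 °C
Reagents that add atoms: none
Why: Ring-closing metathesis of the acrylate with the propenyl group (propene lost) should close ring A as the Z-unsaturated ε-lactone; the trisubstituted C7=C8 alkene is inert.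

**Step 12**
Reactants: 12 11-bromo-4-oxa-A-homodrima-1,7-dien-3-one
Product: 13 11-bromo-12-hydroxy-4-oxa-A-homodrima-1,7-dien-3-one
Conditions: SeO2 (cat.), t-BuOOH, CH2Cl2, rt
Reagents that add atoms: selenium dioxide, O=[Se]=O; tert-butyl hydroperoxide, CC(C)(C)OO
Why: Selenium dioxide allylic oxidation (ene reaction then [2,3] shift) should attack the methyl on the more substituted alkene carbon C8, CH3 being preferred over the tertiary C9–H, with the C7=C8 alkene retained.

**Step 13**
Reactants: 14 5,7-dihydroxy-4-methylphthalide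
Product: 15 6-[(dimethylamino)methyl]-5,7-dihydroxy-4-methylphthalide
Conditions: aq. CH2O, aq. Me2NH, EtOH, rt
Reagents that add atoms: formaldehyde, C=O; dimethylamine, CNC
Why: Phenolic Mannich reaction at C6, the only free ring position and the one activated by both hydroxyls.

**Step 14**
Reactants: 15 6-[(dimethylamino)methyl]-5,7-dihydroxy-4-methylphthalide
Product: 16 5,7-dihydroxy-4,6-dimethylphthalide
Conditions: H2 (4 bar), Pd/C, AcOH, 50 °C
Reagents that add atoms: none
Why: Hydrogenolysis of the ortho-hydroxybenzylic C–N bond should turn the aminomethyl group into the C6 methyl (the future C3′ methyl).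

**Step 15**
Reactants: 13 11-bromo-12-hydroxy-4-oxa-A-homodrima-1,7-dien-3-one; 16 5,7-dihydroxy-4,6-dimethylphthalide
Product: 17 aryl allyl ether joining C12 of 13 to the 5-oxygen of 16 (7-hydroxyl free, C11 bromide intact)
Conditions: PPh3, iPrO2CN=NCO2iPr, THF, 0 °C → rt
Reagents that add atoms: none
Why: Mitsunobu etherification of the primary allylic alcohol by the more acidic 5-hydroxyl (para to the lactone carbonyl); the 7-hydroxyl is hydrogen-bonded to that carbonyl and should stay free.

**Step 16**
Reactants: 17 aryl allyl ether of 13 and 16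
Product: 18 tethered cyclohexa-2,5-dienone (C11 bonded to quaternary C5′; C4′–O–C12 cyclic enol ether in a seven-membered ring; C2′ ketone; C1′=C6′ butenolide; C7=C8)
Conditions: Cs2CO3, NaI (cat.), DMF (high dilution), 60 °C
Reagents that add atoms: none
Why: Intramolecular alkylative dearomatisation: the 7-phenoxide should alkylate through its para carbon C5′ with the tethered primary halide, and because the CH2Br is axial on the α-face of ring B while the ether oxygen is held at C12, the arene should hang outward below that face and present the face of C5′ that gives the configuration of the target.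

**Step 17**
Reactants: 18 tethered cyclohexa-2,5-dienone
Product: 19 bicyclo[4.3.1] enedione (C12 bonded to C3′ and C11 to C5′; C2′ and C4′ ketones; C1′=C6′ alkylidene lactone; C7=C8)
Conditions: Pd(PPh3)4 (cat.), THF, 50 °C
Reagents that add atoms: none
Why: Tsuji–Trost O-to-C allyl transposition: zerovalent palladium ionises the allyl vinylogous ester and the allyl fragment should return through its unhindered C12 terminus to C3′, the central carbon of the 1,3-dione anion, on the only face the C8–C9–C11 tether allows, so C3′ is set cis to C5′ and the alkene ends at C7=C8.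

**Step 18**
Reactants: 19 bicyclo[4.3.1] enedione
Product: 20 2′-oxo precursor of andilesin A (2′-dehydroandilesin A)
Conditions: Fe(acac)3 (cat.), PhSiH3, EtOH/HOCH2CH2OH, 60 °C
Reagents that add atoms: none
Why: An iron hydride formed from Fe(acac)3 and PhSiH3 should transfer a hydrogen atom to C7 of the electron-rich C7=C8 alkene, the tertiary C8 radical should add to C6′ of the alkylidene activated by both the C2′ ketone and the lactone carbonyl, and the C1′ radical should be reduced to the iron enolate and protonated. The closest known reaction type is the hydrogen-atom-transfer-initiated radical conjugate addition of unactivated alkenes to enones (reductive olefin coupling, a Giese reaction), which is used to join congested quaternary carbons. The closure is a transannular 5-exo-trig cyclisation that forms the cyclopentane C8–C9–C11–C5′–C6′, and the same bond turns the bicyclo[4.3.1] core into the bicyclo[2.2.2]octane. C8 and C6′ are set by the two existing bridges, which let C8 reach C6′ only through its α-face on the ring face that already carries C11 and C12; C1′ is set by equilibration of the β-keto lactone, which should place the lactone carbonyl on the side of the C5′ methyl, away from C7 of ring B. The step needs hydrogen-atom transfer to the isolated alkene in preference to the two electron-poor alkenes, which the polarity preference of the metal hydride should secure, and cyclisation faster than reduction of the C8 radical, which the short C8–C6′ distance held by the seven-membered bridge and the strength of the acceptor should secure.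

**Step 19**
Reactants: 20 2′-dehydroandilesin A
Product: 21 andilesin A
Conditions: NaBH4, MeOH/CH2Cl2, −40 °C
Reagents that add atoms: none
Why: Hydride should attack the C2′ ketone from the side of the C12–C8 bridge, anti to the lactone carbonyl on the adjacent C1′, giving the 2′-alcohol cis to that carbonyl; the C4′ ketone between two quaternary carbons and the conjugated ring A lactone should not react at this temperature.

**Compound list**

1 | (R)-(−)-carvone | CC1=CC[C@H](CC1=O)C(C)=C | starting material
2 | (5R)-5-(2-hydroxypropan-2-yl)-2-methylcyclohex-2-en-1-one | CC1=CC[C@H](CC1=O)C(C)(C)O | intermediate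
3 | (5R)-5-(2-hydroxypropan-2-yl)-2,6-dimethylcyclohex-2-en-1-one (both C6 epimers) | CC1=CC[C@H](C(C)C1=O)C(C)(C)O | intermediate
4 | (5R,6S)-5-(2-hydroxypropan-2-yl)-2,6-dimethyl-6-(prop-2-en-1-yl)cyclohex-2-en-1-one | C=CC[C@]1(C)C(=O)C(C)=CC[C@H]1C(C)(C)O | intermediate
5 | (1R,3S,4R,6R)-4-(2-hydroxypropan-2-yl)-1,3-dimethyl-3-(prop-2-en-1-yl)-7-oxabicyclo[4.1.0]heptan-2-one | C=CC[C@]1(C)C(=O)[C@]2(C)O[C@@H]2C[C@H]1C(C)(C)O | intermediate
6 | (1R,4R,5R)-5-(2-hydroxypropan-2-yl)-2,4-dimethyl-4-(prop-2-en-1-yl)cyclohex-2-en-1-ol | C=CC[C@]1(C)C=C(C)[C@H](O)C[C@H]1C(C)(C)O | intermediate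
7 | tributyl({[(1R,4R,5R)-5-(2-hydroxypropan-2-yl)-2,4-dimethyl-4-(prop-2-en-1-yl)cyclohex-2-en-1-yl]oxy}methyl)stannane | C=CC[C@]1(C)C=C(C)[C@H](OC[Sn](CCCC)(CCCC)CCCC)C[C@H]1C(C)(C)O | intermediate
8 | [(1R,5R,6R)-5-(2-hydroxypropan-2-yl)-2,6-dimethyl-6-(prop-2-en-1-yl)cyclohex-2-en-1-yl]methanol | C=CC[C@]1(C)[C@H](CO)C(C)=CC[C@H]1C(C)(C)O | intermediate
9 | 2-[(1R,2S,3R)-3-(bromomethyl)-2,4-dimethyl-2-(prop-2-en-1-yl)cyclohex-4-en-1-yl]propan-2-ol | C=CC[C@]1(C)[C@H](CBr)C(C)=CC[C@H]1C(C)(C)O | intermediate
10 | 2-[(1R,2S,3R)-3-(bromomethyl)-2,4-dimethyl-2-[(1E)-prop-1-en-1-yl]cyclohex-4-en-1-yl]propan-2-ol | C/C=C/[C@]1(C)[C@H](CBr)C(C)=CC[C@H]1C(C)(C)O | intermediate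
11 | 2-[(1R,2S,3R)-3-(bromomethyl)-2,4-dimethyl-2-[(1E)-prop-1-en-1-yl]cyclohex-4-en-1-yl]propan-2-yl prop-2-enoate | C/C=C/[C@]1(C)[C@H](CBr)C(C)=CC[C@H]1C(C)(C)OC(=O)C=C | intermediate
12 | 11-bromo-4-oxa-A-homodrima-1,7-dien-3-one (5α-H, 9β-H, 10β-CH3) | CC1(C)OC(=O)C=C[C@@]2(C)[C@H]1CC=C(C)[C@H]2CBr | intermediate
13 | 11-bromo-12-hydroxy-4-oxa-A-homodrima-1,7-dien-3-one (5α-H, 9β-H, 10β-CH3) | CC1(C)OC(=O)C=C[C@@]2(C)[C@H]1CC=C(CO)[C@H]2CBr | intermediate
14 | 5,7-dihydroxy-4-methylphthalide | O=C1OCc2c(C)c(O)cc(O)c12 | starting material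
15 | 6-[(dimethylamino)methyl]-5,7-dihydroxy-4-methylphthalide | O=C1OCc2c(C)c(O)c(CN(C)C)c(O)c12 | intermediate
16 | 5,7-dihydroxy-4,6-dimethylphthalide | O=C1OCc2c(C)c(O)c(C)c(O)c12 | intermediate
17 | 5-O-(C12) aryl allyl ether of 13 and 16 (7-hydroxyl free, C11 bromide) | CC1(C)OC(=O)C=C[C@@]2(C)[C@H]1CC=C(COc3c(C)c(O)c4C(=O)OCc4c3C)[C@H]2CBr | intermediate
18 | tethered cyclohexa-2,5-dienone (C11–C5′ bond, C4′–O–C12 enol ether, C2′ ketone, C1′=C6′) | CC1(C)OC(=O)C=C[C@@]2(C)[C@H]1CC=C3COC4=C(C)C(=O)C5=C(COC5=O)[C@@]4(C)C[C@@H]23 | intermediate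
19 | bicyclo[4.3.1] enedione (C12–C3′ and C11–C5′ bonds, C2′ and C4′ ketones, C1′=C6′, C7=C8) | CC1(C)OC(=O)C=C[C@@]2(C)[C@H]1CC=C3C[C@]4(C)C(=O)[C@](C)(C[C@@H]23)C5=C(C4=O)C(=O)OC5 | intermediate
20 | 2′-dehydroandilesin A (2′-ketone) | CC1(C)OC(=O)C=C[C@@]2(C)[C@H]1CC[C@]13C[C@]4(C)C(=O)[C@](C)(C[C@@H]21)[C@]31COC(=O)[C@H]1C4=O | intermediate
21 | andilesin A | CC1(C)OC(=O)C=C[C@@]2(C)[C@H]1CC[C@]13C[C@]4(C)C(=O)[C@](C)(C[C@@H]21)[C@]31COC(=O)[C@H]1[C@H]4O | target

**Step count and risks**

Total step count: 19. Longest linear sequence: 17 (steps 1–12 and 15–19).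

Three steps most likely to fail:

1. Step 16. The alkylation may take the other ortho carbon of the ether (C3′) instead of C5′, or the wrong face of C5′; a wrong C5′ epimer could not close the cyclopentane later and would be lost. The facial preference rests on a hand conformational analysis, not on a calculation. Fallback, setting out from 13 and 16 and coming back at 19: the order of the two C–C bonds would be reversed. Alcohol 13 would be converted with ClCO2Me/pyridine into the allylic methyl carbonate F1. F1 and 16 with Pd(PPh3)4 should give, by Tsuji–Trost dearomatising C-allylation at C3′ (the carbon between the two hydroxyls, the most nucleophilic site), the C3′-allylated cyclohexadienone F2. Cs2CO3/NaI in DMF should then close the seven-membered ring by vinylogous alkylation of the dienolate at C5′ with the C11 bromide, which can only happen on the face that already carries C12, giving 19.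

2. Step 17. After ionisation the allyl fragment may collapse back on oxygen or lose a proton to a diene instead of closing the seven-membered carbocycle. Fallback, setting out from 18 and coming back at 20: Pd(PPh3)4 with HCO2H/Et3N should reduce the allyl fragment at its more substituted terminus C7 and free the enol, giving the exo-methylene dienol F3 (C8=C12, linear 2,4-cyclohexadienone with 2′-enol). Heating F3 in toluene at about 130 °C should close C12–C3′ and C8–C6′ together in an intramolecular Diels–Alder reaction of the 6,6-disubstituted cyclohexadienone, and tautomerisation of the adduct enol would give 20.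

3. Step 18. Reduction of the C8 radical (net hydrogenation of C7=C8) or conjugate reduction of the alkylidene may outrun the transannular addition. Fallback, setting out from 19 and coming back at 20: a two-electron route. A Lewis acid (ZnBr2 or Me2AlCl, CH2Cl2) should promote an intramolecular ene reaction of the alkylidene β-keto lactone with the C7=C8 alkene, forming C8–C6′ with transfer of a C6 hydrogen to C1′ and giving the 6,7-didehydro cage ketone F4. Hydrogenation with RhCl(PPh3)3/H2 should then reduce the unconjugated C6=C7 bond in preference to the conjugated, hindered ring A alkene and give 20.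

**Further compounds**

F1 | step 16 | allylic methyl carbonate of 13 (12-O-methoxycarbonyl) | CC1(C)OC(=O)C=C[C@@]2(C)[C@H]1CC=C(COC(=O)OC)[C@H]2CBr
F2 | step 16 | C3′-allylated cyclohexa-2,4-dienone (C12–C3′ bond, 2′-enol, C5′ still sp2, C11 bromide) | CC1(C)OC(=O)C=C[C@@]2(C)[C@H]1CC=C(C[C@]3(C)C(=O)C(C)=C4COC(=O)C4=C3O)[C@H]2CBr
F3 | step 17 | exo-methylene dienol (C8=C12, C11–C5′ bond, 4′-ketone, 2′-enol, C1′=C6′) | CC1(C)OC(=O)C=C[C@@]2(C)[C@H]1CCC(=C)[C@H]2C[C@@]3(C)C(=O)C(C)=C(O)C4=C3COC4=O
F4 | step 18 | 6,7-didehydro derivative of 20 | CC1(C)OC(=O)C=C[C@@]2(C)[C@H]1C=C[C@]13C[C@]4(C)C(=O)[C@](C)(C[C@@H]21)[C@]31COC(=O)[C@H]1C4=O
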